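The numbering is that of eudesmane. Ring A is C1-C2-C3-C4-C5-C10 and ring B is C5-C10. C14 is the CH3 on C10, C15 is the CH2O on C4, and C11-C13 is the acrylate on C7.
Cuts: C15-O (ester), C4-C15, and the oxidation level of C12. Then C3 is taken out of ring A (retro one-carbon ring expansion), followed by C4-C5 (keto ester coupling) and C10-C1 (Michael addition).
Forward: ring B is bought as (+)-dihydrocarvone and methyl acrylate brings C1, C2 and C4. Closure of C4-C5 gives a cis-hydrindan-1-one, which is ring A one carbon short, and CH2 insertion makes the decalone. Enol triflate formation, side-chain oxidation, hydroxymethylation and esterification follow.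
Enabling feature: C4 of ring A is an sp2 carbon flanked by the methylene C3 and the ring-fusion methine C5. Written as C4=O it is the retron of CH2 insertion into the C(=O)-CH2 bond of a cyclopentanone. It also makes C5-H exchangeable, and its kinetic enolate places C3=C4.
Stereochemistry: C7 comes from the chiral pool and C10 from the (R)-1-phenylethylamine imine (reagent control). C5 is set by equilibration to the trans-decalone once the ring has grown, and the E-alkene comes from trans-p-coumaric acid.

Key step: step 4

Assumption: commercial (+)-dihydrocarvone is (5R) and a mixture of C2 epimers, which is harmless because this carbon (the later C10) becomes trigonal in step 2.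

Step 1
Reactants: 1 (+)-dihydrocarvone; 2 (R)-1-phenylethylamine
Product: 3 (5R)-2-methyl-N-[(1R)-1-phenylethyl]-5-(prop-1-en-2-yl)cyclohexan-1-imine
Conditions: cat. p-TsOH, toluene, reflux, Dean-Stark trap
Reagents that add atoms: none
Why: Acid-catalysed ketone-amine condensation driven by azeotropic removal of water gives the ketimine, and no stereocentre of the target is set here because C7 is untouched and the methyl-bearing carbon is still epimerisable.

Step 2
Reactants: 3 ketimine; 4 methyl acrylate
Product: 6 methyl 3-[(1S,4R)-1-methyl-2-oxo-4-(prop-1-en-2-yl)cyclohexyl]propanoate, via alkylated imine 5 (not isolated)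
Conditions: methyl acrylate (excess), THF, 40 °C; then 20% aq AcOH, rt
Reagents that add atoms: water, SMILES O
Why: Asymmetric Michael addition of a chiral ketimine through its more substituted secondary enamine tautomer (aza-ene-like transition state with N-H transfer): the acrylate is taken up on the enamine face turned away from the phenyl group of the (R)-auxiliary, which should override the substrate bias and set quaternary C10 with CH3 cis to the C7 isopropenyl group, and mild acid hydrolysis then frees ketone and amine.

Step 3
Reactants: 6 keto ester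
Product: 8 (3aS,6R,7aS)-3a-methyl-6-(prop-1-en-2-yl)octahydro-1H-inden-1-one (cis-fused; ketone carbon = C4), via cyclic enol ether 7 (not isolated)
Conditions: TiCl3(DME)1.5, Zn-Cu couple, DME, reflux, slow addition of 6; then 1 M HCl, THF, rt
Reagents that add atoms: water, SMILES O
Why: Titanium-induced keto ester cyclisation (McMurry-type reductive carbonyl coupling, five-membered ring closure between ketone carbon C5 and ester carbon C4) gives the cyclic enol ether, and its acid hydrolysis protonates C5 under equilibrating conditions to the more stable cis-hydrindanone.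

Step 4
Reactants: 8 cis-hydrindanone
Product: 11 (4aR,7R,8aR)-4a-methyl-7-(prop-1-en-2-yl)octahydronaphthalen-1(2H)-one (trans-fused 15-nor-eudesm-11-en-4-one; 5-alpha-H, 10-beta-CH3), via alpha-silyl ketone 9 (not isolated), via cis-decalone 10 (not isolated)
Conditions: Me3SiCHN2, BF3·OEt2, CH2Cl2, -78 to -20 °C; then NaOMe (cat.), MeOH, rt
Reagents that add atoms: (trimethylsilyl)diazomethane, SMILES C[Si](C)(C)C=[N+]=[N-]
Why: BF3 activates the cyclopentanone carbonyl C4=O of 8, the nucleophilic carbon of Me3SiCHN2 adds from the convex face of the cis-hydrindanone, and in the beta-oxido diazonium ion the C4-C2 bond antiperiplanar to C-N2 shifts to the former diazo carbon as N2 leaves, so that this carbon enters ring A as C3 (Buchner-Curtius-Schlotterbeck / Tiffeneau-Demjanov-type one-carbon ring expansion, well known for 2-substituted cyclopentanones). No ring is closed: ring A grows from five to six members by a 1,2-shift, and ring B, C7 and C10 are spectators. The step needs migration of the methylene C2 and not of the methine C5, which is secured by the bulky silyl group avoiding the branched C5 side in the reactive rotamer and by the usual preference of Lewis acid promoted diazoalkane insertion for the less substituted carbon. A second insertion is held back because the first product is the hindered alpha-silyl ketone 9, and the isopropenyl group is inert to the metal-free diazoalkane. Methoxide in methanol then removes silicon and exchanges C5-H: the cis fusion is the stable one in the five-membered ketone, but in the six-membered ketone the trans-decalone with equatorial C7 substituent should be, so C5 (5-alpha-H) is set under thermodynamic control by C10 and C7. The event thus delivers the ring size, a C4 carbonyl that a Robinson annulation cannot place, and the last stereocentre.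

Step 5
Reactants: 11 trans-decalone
Product: 13 15-nor-eudesma-3,11-dien-4-yl trifluoromethanesulfonate (5-alpha-H, 7-alpha-H, 10-beta-CH3), via lithium enolate 12 (not isolated)
Conditions: LDA, THF, -78 °C; then PhNTf2, -78 °C to rt
Reagents that add atoms: N-phenylbis(trifluoromethanesulfonimide), SMILES O=S(=O)(N(c1ccccc1)S(=O)(=O)C(F)(F)F)C(F)(F)F
Why: Kinetic deprotonation with the hindered amide removes a C3 proton rather than the tertiary C5-H, and O-triflation of the enolate (enol triflate synthesis) fixes the C3=C4 double bond and leaves C5 untouched.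

Step 6
Reactants: 13 enol triflate
Product: 15 4-(trifluoromethylsulfonyloxy)-15-nor-eudesma-3,11(13)-dien-12-al, via allylic alcohol 14 (not isolated)
Conditions: SeO2 (cat.), t-BuOOH, CH2Cl2, rt; then MnO2, CH2Cl2, rt
Reagents that add atoms: tert-butyl hydroperoxide, SMILES CC(C)(C)OO
Why: Riley-type allylic oxidation (ene reaction followed by 2,3-sigmatropic shift) should touch only the electron-rich 1,1-disubstituted alkene because the enol triflate alkene is deactivated, and MnO2 carries the primary allylic alcohol on to the 2-substituted propenal.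

Step 7
Reactants: 15 enal
Product: 16 4-(trifluoromethylsulfonyloxy)-15-nor-eudesma-3,11(13)-dien-12-oic acid
Conditions: NaClO2, NaH2PO4, 2-methyl-2-butene, t-BuOH/H2O, rt
Reagents that add atoms: sodium chlorite, SMILES [Na+].[O-]Cl=O
Why: Pinnick oxidation converts the enal into the acrylic acid under buffered conditions that spare the terminal methylene group and the enol triflate, the scavenger alkene taking up the hypochlorous acid.

Step 8
Reactants: 16 acrylic acid
Product: 17 methyl 4-(trifluoromethylsulfonyloxy)-15-nor-eudesma-3,11(13)-dien-12-oate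
Conditions: MeI, K2CO3, DMF, rt
Reagents that add atoms: iodomethane, SMILES CI
Why: SN2 O-alkylation of the potassium carboxylate with iodomethane gives the methyl ester under conditions too mild to deconjugate the acrylate or epimerise C7.

Step 9
Reactants: 17 enol triflate ester
Product: 18 methyl 15-hydroxyeudesma-3,11(13)-dien-12-oate (5-alpha-H, 7-alpha-H, 10-beta-CH3)
Conditions: Bu3SnCH2OH, Pd(PPh3)4 (cat.), LiCl, 1,4-dioxane, 100 °C
Reagents that add atoms: (tributylstannyl)methanol, SMILES CCCC[Sn](CCCC)(CCCC)CO
Why: Stille coupling of an enol triflate with (tributylstannyl)methanol (oxidative addition to zerovalent palladium, chloride-assisted transmetallation, reductive elimination) forms C4-C15 with the C3=C4 position retained and tolerates the acrylate ester.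

Step 10
Reactants: 18 allylic alcohol; 19 trans-p-coumaric acid
Product: 20 methyl 15-[(E)-3-(4-hydroxyphenyl)prop-2-enoyloxy]eudesma-3,11(13)-dien-12-oate (5R,7R,10R), the target
Conditions: PPh3, DIAD, THF, 0 °C to rt
Reagents that add atoms: none
Why: Mitsunobu esterification of the primary allylic alcohol: the carboxylic acid is far more acidic than the phenol, so only the carboxylate attacks the alkoxyphosphonium ion at C15 (SN2, no allylic shift expected), and the E-alkene of 19 is retained.

Compound list
1 | (+)-dihydrocarvone, (5R)-2-methyl-5-(prop-1-en-2-yl)cyclohexan-1-one, C2 epimers | C=C(C)[C@@H]1CCC(C)C(=O)C1 | starting material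
2 | (R)-1-phenylethylamine | C[C@H](c1ccccc1)N | starting material
3 | ketimine of 1 and 2 | C=C(C)[C@@H]1CCC(C)C(=N[C@H](C)c2ccccc2)C1 | intermediate
4 | methyl acrylate | C=CC(=O)OC | starting material
5 | alkylated imine (quaternary C10 set) | C=C(C)[C@@H]1CC[C@@](C)(CCC(=O)OC)C(=N[C@H](C)c2ccccc2)C1 | intermediate
6 | methyl 3-[(1S,4R)-1-methyl-2-oxo-4-(prop-1-en-2-yl)cyclohexyl]propanoate | C=C(C)[C@@H]1CC[C@@](C)(CCC(=O)OC)C(=O)C1 | intermediate
7 | cyclic methyl enol ether, 3-methoxy-7a-methyl-5-(prop-1-en-2-yl)-2,4,5,6,7,7a-hexahydro-1H-indene | C=C(C)[C@@H]1CC[C@@]2(C)CCC(OC)=C2C1 | intermediate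
8 | (3aS,6R,7aS)-3a-methyl-6-(prop-1-en-2-yl)octahydro-1H-inden-1-one, cis-fused | C=C(C)[C@@H]1CC[C@@]2(C)CCC(=O)[C@H]2C1 | intermediate
9 | cis-fused 3-(trimethylsilyl)-15-nor-eudesm-11-en-4-one | C=C(C)[C@@H]1CC[C@@]2(C)CCC([Si](C)(C)C)C(=O)[C@H]2C1 | intermediate
10 | (4aR,7R,8aS)-4a-methyl-7-(prop-1-en-2-yl)octahydronaphthalen-1(2H)-one, cis-fused | C=C(C)[C@@H]1CC[C@@]2(C)CCCC(=O)[C@H]2C1 | intermediate
11 | (4aR,7R,8aR)-4a-methyl-7-(prop-1-en-2-yl)octahydronaphthalen-1(2H)-one, trans-fused | C=C(C)[C@@H]1CC[C@@]2(C)CCCC(=O)[C@@H]2C1 | intermediate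
12 | lithium C3=C4 enolate of 11 | [Li+].C=C(C)[C@@H]1CC[C@@]2(C)CCC=C([O-])[C@@H]2C1 | intermediate
13 | 15-nor-eudesma-3,11-dien-4-yl trifluoromethanesulfonate | C=C(C)[C@@H]1CC[C@@]2(C)CCC=C(OS(=O)(=O)C(F)(F)F)[C@@H]2C1 | intermediate
14 | 12-hydroxy-15-nor-eudesma-3,11(13)-dien-4-yl trifluoromethanesulfonate | C=C(CO)[C@@H]1CC[C@@]2(C)CCC=C(OS(=O)(=O)C(F)(F)F)[C@@H]2C1 | intermediate
15 | 4-(trifluoromethylsulfonyloxy)-15-nor-eudesma-3,11(13)-dien-12-al | C=C(C=O)[C@@H]1CC[C@@]2(C)CCC=C(OS(=O)(=O)C(F)(F)F)[C@@H]2C1 | intermediate
16 | 4-(trifluoromethylsulfonyloxy)-15-nor-eudesma-3,11(13)-dien-12-oic acid | C=C(C(=O)O)[C@@H]1CC[C@@]2(C)CCC=C(OS(=O)(=O)C(F)(F)F)[C@@H]2C1 | intermediate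
17 | methyl 4-(trifluoromethylsulfonyloxy)-15-nor-eudesma-3,11(13)-dien-12-oate | C=C(C(=O)OC)[C@@H]1CC[C@@]2(C)CCC=C(OS(=O)(=O)C(F)(F)F)[C@@H]2C1 | intermediate
18 | methyl 15-hydroxyeudesma-3,11(13)-dien-12-oate | C=C(C(=O)OC)[C@@H]1CC[C@@]2(C)CCC=C(CO)[C@@H]2C1 | intermediate
19 | trans-p-coumaric acid | O=C(O)/C=C/c1ccc(O)cc1 | starting material
20 | methyl 15-[(E)-p-coumaroyloxy]eudesma-3,11(13)-dien-12-oate (5R,7R,10R) | C=C(C(=O)OC)[C@@H]1CC[C@@]2(C)CCC=C(COC(=O)/C=C/c3ccc(O)cc3)[C@@H]2C1 | target

Total step count: 10. Longest linear sequence: 10 steps (1 to 20).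

Steps most likely to fail

1. Step 4.
- What may go wrong: the methine C5 may migrate in competition with C2. A second insertion into the more reactive six-membered ketone is possible. The cis/trans equilibrium at C5 may be too shallow.
- Fallback, from 8 back to 11: kinetic enolisation of 8 (LDA, Me3SiCl, THF, -78 °C) gives the less substituted silyl enol ether F1.
- Simmons-Smith cyclopropanation of this most electron-rich alkene (Et2Zn, CH2I2, one equivalent) gives the siloxycyclopropane F2.
- FeCl3 in DMF cleaves the inner cyclopropane bond by one-electron oxidation to the ring-enlarged beta-chloro ketone F3.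
- NaOAc in hot MeOH eliminates HCl and equilibrates C5 to the trans-fused enone F4, and conjugate reduction with LiBH(s-Bu)3 gives 11.
- In this sequence the site of insertion is fixed by the enol ether and not by migratory aptitude.

2. Step 3.
- What may go wrong: intermolecular pinacol coupling or plain reduction of the hindered ketone may outrun the ring closure onto the ester.
- Fallback, from 3 back to 8: imine 3 is added to acrylonitrile in the same way to give the alkylated imine F5, which aqueous AcOH hydrolyses to the keto nitrile F6.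
- Reductive ketyl-nitrile cyclisation (Zn, Me3SiCl, 2,6-lutidine, THF, reflux; then aq HCl) closes C4-C5 and gives the cis-fused alpha-hydroxy ketone F7.
- Acetylation (Ac2O, DMAP, Et3N) gives the acetate F8, and SmI2 in THF/MeOH removes the alpha-acetoxy group to give 8.

3. Step 6.
- What may go wrong: the ene step may abstract the tertiary C7-H instead of a methyl hydrogen, giving oxygenation at C7. Conversion may be low, and organoselenium residues may persist.
- Fallback, from 13 back to 15: ene-type chlorination of the isopropenyl group with CeCl3·7H2O and NaOCl in CH2Cl2/H2O gives the allylic chloride F9.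
- Kornblum-type oxidation with N-methylmorpholine N-oxide in MeCN converts F9 into enal 15.

Further compounds
F1 | step 4 | kinetic trimethylsilyl enol ether of 8 (C2=C4) | C=C(C)[C@@H]1CC[C@@]2(C)CC=C(O[Si](C)(C)C)[C@H]2C1
F2 | step 4 | siloxycyclopropane from F1 | C=C(C)[C@@H]1CC[C@@]2(C)CC3CC3(O[Si](C)(C)C)[C@H]2C1
F3 | step 4 | 2-chloro-15-nor-eudesm-11-en-4-one, cis-fused | C=C(C)[C@@H]1CC[C@@]2(C)CC(Cl)CC(=O)[C@H]2C1
F4 | step 4 | 15-nor-eudesma-2,11-dien-4-one, trans-fused | C=C(C)[C@@H]1CC[C@@]2(C)CC=CC(=O)[C@@H]2C1
F5 | step 3 | alkylated imine from 3 and acrylonitrile | C=C(C)[C@@H]1CC[C@@](C)(CCC#N)C(=N[C@H](C)c2ccccc2)C1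
F6 | step 3 | 3-[(1S,4R)-1-methyl-2-oxo-4-(prop-1-en-2-yl)cyclohexyl]propanenitrile | C=C(C)[C@@H]1CC[C@@](C)(CCC#N)C(=O)C1
F7 | step 3 | cis-fused 7a-hydroxy-3a-methyl-6-(prop-1-en-2-yl)octahydro-1H-inden-1-one | C=C(C)[C@@H]1CC[C@@]2(C)CCC(=O)[C@@]2(O)C1
F8 | step 3 | acetate of F7 | C=C(C)[C@@H]1CC[C@@]2(C)CCC(=O)[C@@]2(OC(C)=O)C1
F9 | step 6 | 12-chloro-15-nor-eudesma-3,11(13)-dien-4-yl trifluoromethanesulfonate | C=C(CCl)[C@@H]1CC[C@@]2(C)CCC=C(OS(=O)(=O)C(F)(F)F)[C@@H]2C1
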